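A direct plan would dimerise dodec-1-ene A1 by olefin self-metathesis with the second-generation Grubbs catalyst to docos-11-ene A2 (E/Z mixture), with ethene stripped off.
It would then subject A2 to isomerising alkoxycarbonylation with carbon monoxide A3 and 2-phenylethanol A4 under Pd(OAc)2, a bulky diphosphine and CH3SO3H, passing through docos-1-ene A5 to give 2-phenylethyl tricosanoate A6.
Weak point 1, the isomerising alkoxycarbonylation: the double bond of A2 would have to walk ten positions from the centre of the chain to the disfavoured terminal isomer A5 and be trapped there by an alcohol that is bulkier and slower than methanol. This would need days under pressure of A3 and a large excess of A4 in strong acid (ether and styrene formation), and branched esters or unreacted internal olefins would be hard to remove from the waxy ester A6.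
Weak point 2, the self-metathesis of A1: chain-length fidelity would depend entirely on suppressing ruthenium hydride isomerisation. Any migration would give C21 and C23 olefins and, after carbonylation, C22 and C24 esters that cannot be separated from A6.
Weak point 3, the alkene detour as a whole: an alkene would be built only to be erased, and the E/Z and positional mixtures would allow no intermediate to be purified to a single compound before the last step.

**Retrosynthetic overview**

- Feature addressed: the unbranched, odd-numbered C23 acyl chain (C1 = ester carbonyl, C23 = methyl). The only ring, the benzene ring, is bought in the alcohol, and no ring is formed in the route.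
- Key disconnection: the C4–C5 single bond inside the saturated chain, formed by anodic crossed Kolbe coupling of two carboxylic acids with loss of two CO2. C1–C4 come from glutaric anhydride 1, opened by 2-phenylethanol 2 to half-ester 3. C5–C23 come from icosanoic acid 4. Radicals 5 and 6 combine to target 7.
- How the weak steps are avoided: no alkene ever exists, so the chain length is fixed by two single, purifiable acids (20 + 5 − 2 = 23). The ester is made first by a ring opening that needs no excess alcohol, no strong acid and no CO pressure.

Key step: step 2

Assumption: glutaric anhydride, 2-phenylethanol and icosanoic acid are taken as commercial single-homologue materials; the acyl chain is numbered from the ester carbonyl (C1) to the methyl group (C23).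

**Route**

Step 1
Reactants: 1 glutaric anhydride (oxane-2,6-dione); 2 2-phenylethanol
Product: 3 5-oxo-5-(2-phenylethoxy)pentanoic acid (mono-2-phenylethyl glutarate)
Conditions: 1 (1.0 equiv), 2 (1.0 equiv), DMAP (5 mol %), toluene, 80 °C, 6 h; dilute aqueous HCl wash, solvent removed
Reagents that add atoms: none
Why: Nucleophilic ring opening of a cyclic anhydride by a primary alcohol (DMAP-catalysed acyl transfer) should stop cleanly at the half-ester, because the carboxylic acid that is released cannot acylate a second alcohol under these conditions; no stereocentre is involved.

Step 2
Reactants: 3 5-oxo-5-(2-phenylethoxy)pentanoic acid (4 equiv); 4 icosanoic acid (arachidic acid, 1 equiv)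
Product: 7 2-phenylethyl tricosanoate, via nonadecyl radical 5 (not isolated), via 4-oxo-4-(2-phenylethoxy)butyl radical 6 (not isolated)
Conditions: KOH (5 mol % of total CO2H), MeOH, 50 °C, undivided cell, smooth Pt anode and Pt cathode, constant current about 0.2 A cm−2, polarity reversed every few minutes, stopped while the electrolyte is still faintly acidic (about 1.3 F per mol CO2H); AcOH quench; extraction into hexane, SiO2 (hexane, then hexane/EtOAc 95:5), recrystallisation from acetone
Reagents that add atoms: none
Why: Crossed Kolbe electrolysis (Brown–Walker type anodic decarboxylative radical coupling): both carboxylates are discharged by one-electron oxidation at the platinum anode, lose CO2 to give the primary radicals 5 and 6 in the dense layer at the electrode, and these combine to form the C4–C5 bond while the cathode turns the carboxyl protons into H2. The closest known reaction type is the mixed anodic coupling of a fatty acid with an alkyl hydrogen alkanedioate in partly neutralised methanol, the classical way to lengthen fatty acids. No ring is closed and no stereocentre is formed. The selectivity needed is crossed over symmetrical coupling, and it is secured statistically by the fourfold excess of the cheap half-ester 3, so that most nonadecyl radicals should meet radical 6; the two symmetrical dimers (a C38 alkane and a C8 diester) differ strongly from 7 in polarity and should be removed on silica. The radical pathway should prevail over the cation (Hofer–Moest) pathway because both radicals are unbranched and primary and because smooth platinum, high current density and a weakly acidic electrolyte are used. The 2-phenylethyl ester should survive because the carboxylic acid/carboxylate buffer keeps methoxide negligible as long as the run is stopped before the electrolyte turns alkaline, and the benzene ring should be shielded from oxidation by the carboxylate layer on the anode.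

**Compound list**

1 | glutaric anhydride (oxane-2,6-dione) | O=C1CCCC(=O)O1 | starting material
2 | 2-phenylethanol | OCCc1ccccc1 | starting material
3 | 5-oxo-5-(2-phenylethoxy)pentanoic acid | OC(=O)CCCC(=O)OCCc1ccccc1 | intermediate
4 | icosanoic acid (arachidic acid) | CCCCCCCCCCCCCCCCCCCC(=O)O | starting material
5 | nonadecyl radical (formed at the anode, not isolated) | [CH2]CCCCCCCCCCCCCCCCCC | intermediate
6 | 4-oxo-4-(2-phenylethoxy)butyl radical (formed at the anode, not isolated) | [CH2]CCC(=O)OCCc1ccccc1 | intermediate
7 | 2-phenylethyl tricosanoate (achiral) | CCCCCCCCCCCCCCCCCCCCCCC(=O)OCCc1ccccc1 | target

Total step count: 2. Longest linear sequence: 2 steps.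

**Steps most likely to fail**

The route has only two steps, so both are ranked, and step 2 is entered twice because it can fail by two unrelated processes.

1. Step 2, loss of the crossed coupling. The waxy products may film over the anode, or the long-chain carboxylate may crowd the half-ester out of the electrode layer, so that the current goes into symmetrical dimers and solvent oxidation. The fallback avoids electrolysis and forms the C5–C6 bond by copper catalysis. It sets out from 2: acid-catalysed esterification with purchased 5-bromopentanoic acid (TsOH, toluene, Dean–Stark trap) would give 2-phenylethyl 5-bromopentanoate F1. Octadecylmagnesium bromide F2, made from purchased 1-bromooctadecane and magnesium in THF, would then be added slowly to F1 with Li2CuCl4 (3 mol %, divalent copper) in THF/NMP at 0 °C. This copper-catalysed alkyl–alkyl coupling of a Grignard reagent with a primary bromide is known to spare esters, and it comes back to the route at 7.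

2. Step 2, methanolysis of the 2-phenylethyl ester. If the electrolyte turns alkaline near the end of the run, methoxide could exchange the ester and give mixed methyl and 2-phenylethyl products. The fallback carries a methyl ester through the electrolysis and installs the alcohol last. It sets out from 1 and 4: methanolysis of 1 (MeOH, reflux) would give 5-methoxy-5-oxopentanoic acid F3. Crossed Kolbe electrolysis of F3 with 4 under the conditions of step 2 would give methyl tricosanoate F4, exchange with the solvent then being degenerate. Transesterification of F4 with 2 catalysed by Ti(OiPr)4 at 120 °C, with methanol distilled off, comes back to the route at 7.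

3. Step 1, incomplete ring opening or acyl scrambling. Prolonged heating could leave free alcohol 2 or redistribute the half-ester into diester and glutaric acid, and free alcohol would then be oxidised at the anode in step 2. The fallback uses a protected half-acid. It sets out from 2: Steglich esterification (DCC, DMAP cat., CH2Cl2, room temperature) with purchased 5-tert-butoxy-5-oxopentanoic acid would give tert-butyl 2-phenylethyl pentanedioate F5. Cleavage of the tert-butyl ester with CF3CO2H in CH2Cl2 comes back to the route at 3.

**Further compounds**

F1 | step 2 | 2-phenylethyl 5-bromopentanoate | BrCCCCC(=O)OCCc1ccccc1
F2 | step 2 | octadecylmagnesium bromide | CCCCCCCCCCCCCCCCCC[Mg]Br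
F3 | step 2 | 5-methoxy-5-oxopentanoic acid | COC(=O)CCCC(=O)O
F4 | step 2 | methyl tricosanoate | CCCCCCCCCCCCCCCCCCCCCCC(=O)OC
F5 | step 1 | tert-butyl 2-phenylethyl pentanedioate | CC(C)(C)OC(=O)CCCC(=O)OCCc1ccccc1
A1 | direct plan | dodec-1-ene | CCCCCCCCCCC=C
A2 | direct plan | docos-11-ene (E isomer shown) | CCCCCCCCCC/C=C/CCCCCCCCCC
A3 | direct plan | carbon monoxide | [C-]#[O+]
A4 | direct plan | 2-phenylethanol | OCCc1ccccc1
A5 | direct plan | docos-1-ene | CCCCCCCCCCCCCCCCCCCCC=C
A6 | direct plan | 2-phenylethyl tricosanoate | CCCCCCCCCCCCCCCCCCCCCCC(=O)OCCc1ccccc1
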